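**Plan**
1. Numbering: ring C1 (CH carrying the side chain), C2 (CH–O), C3 (C=O), C4 (C–CH3), C5 (oxirane CH), C6 (CH2); side chain C7 (=CH2), C8 (CH–O), C9, C10, C11.
2. Cuts, in order: the C10–C11 oxirane back to the alkene; the two angelates and the C3 ketone back to a triol; C7–C8 (alkenyl triflate + 4-methylpent-3-enal); then C1–C6 and C4–C5 together, which opens the epoxycyclohexane to an acyclic keto β-keto sulfone and a vinylsulfonium salt.
3. Forward: D-threitol acetonide supplies C1–C4; one cascade closes the six-membered ring and the C4–C5 oxirane; the side chain is joined at C7–C8; the esters, the C3 ketone and the C10–C11 oxirane come last.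
4. Enabling feature: C4 is a methyl-bearing oxirane carbon next to C5H–C6H2, so it can be a former methyl ketone attacked by the ylide end of a two-carbon vinylsulfonium unit whose other end is bonded to C1, a carbon made acidic by the C7 carbonyl and a removable sulfonyl group.
5. Stereochemistry: C2 from the chiral pool; C4/C5 from the C3 oxygen (chiral pool, later oxidised) held in a trans-fused acetonide; C1 by equilibration after desulfonylation (both C1 epimers converge); C8 by a ligand-controlled Ni/Cr coupling; C10 by Shi epoxidation.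

Key step: step 7

Assumption: in step 11 the (R)-oxazoline sulfonamide ligand is taken to give the 8S carbinol by analogy with couplings of 2-substituted alkenyl electrophiles with unbranched aldehydes; should the 8R carbinol prevail, the (S)-ligand is used.

**Route**

Step 1
Reactants: 1 (4R,5R)-2,2-dimethyl-1,3-dioxolane-4,5-dimethanol
Product: 2 [(4R,5R)-5-(hydroxymethyl)-2,2-dimethyl-1,3-dioxolan-4-yl]methyl 4-methylbenzenesulfonate
Conditions: NaH (1.0 equiv), THF, 0 °C; TsCl (1.0 equiv), 0 to 23 °C
Reagents that add atoms: 4-toluenesulfonyl chloride, Cc1ccc(cc1)S(=O)(=O)Cl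
Why: O-sulfonylation of the mono-alkoxide of a C2-symmetric diol, so either hydroxyl gives the same product and no stereocentre is touched.

Step 2
Reactants: 2 mono-tosylate
Product: 3 [(4R,5S)-2,2-dimethyl-5-(phenylsulfonylmethyl)-1,3-dioxolan-4-yl]methanol
Conditions: PhSO2Na, nBu4NI (cat.), DMF, 80 °C
Reagents that add atoms: sodium benzenesulfinate, [Na+].[O-]S(=O)c1ccccc1
Why: SN2 S-alkylation of the sulfinate by the primary tosylate installs the sulfonyl group on the future C1; the trans ring fusion that cyclisation of the free hydroxyl would need keeps that side reaction out.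

Step 3
Reactants: 3 hydroxy sulfone
Product: 4 (4S,5S)-2,2-dimethyl-5-(phenylsulfonylmethyl)-1,3-dioxolane-4-carbaldehyde
Conditions: Dess–Martin periodinane, CH2Cl2, 23 °C
Reagents that add atoms: none
Why: Dess–Martin oxidation of the primary alcohol; the α-centre already has the more stable trans-dioxolane configuration, so epimerisation is not a concern.

Step 4
Reactants: 4 aldehyde
Product: 5 1-[(4R,5S)-2,2-dimethyl-5-(phenylsulfonylmethyl)-1,3-dioxolan-4-yl]ethan-1-ol (both carbinol epimers)
Conditions: MeMgBr, THF, −78 °C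
Reagents that add atoms: methylmagnesium bromide, C[Mg]Br
Why: Grignard addition to the aldehyde is much faster than deprotonation of the sulfone at −78 °C; the new carbinol centre is oxidised away in step 6, so its configuration is irrelevant.

Step 5
Reactants: 5 secondary alcohol
Product: 6 1-[(4S,5R)-5-(1-hydroxyethyl)-2,2-dimethyl-1,3-dioxolan-4-yl]-1-(phenylsulfonyl)propan-2-ol (mixture at the three centres outside the ring)
Conditions: nBuLi (2.2 equiv), THF, −78 °C; CH3CHO, −78 °C
Reagents that add atoms: acetaldehyde, CC=O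
Why: the alkoxide/α-sulfonyl carbanion dianion adds through carbon to acetaldehyde (β-hydroxy sulfone formation as in the first stage of a Julia olefination); the new centres are removed or reset later.

Step 6
Reactants: 6 diol
Product: 7 1-[(4S,5S)-5-acetyl-2,2-dimethyl-1,3-dioxolan-4-yl]-1-(phenylsulfonyl)propan-2-one (both C1 epimers)
Conditions: Dess–Martin periodinane (3 equiv), CH2Cl2, 23 °C
Reagents that add atoms: none
Why: Dess–Martin oxidation of both secondary alcohols gives the C4 methyl ketone and the C7 β-keto sulfone in one operation.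

Step 7
Reactants: 7 diketo sulfone; 8 diphenyl(vinyl)sulfonium trifluoromethanesulfonate
Product: 11 1-acetyl-4,5-epoxy-2,3-(isopropylidenedioxy)-4-methyl-1-(phenylsulfonyl)cyclohexane ((2S,3S,4R,5R) in the numbering of the plan; both C1 epimers), via sulfonium ylide 9 (not isolated), via betaine 10 (not isolated)
Conditions: 8 (1.3 equiv), DBU (2.0 equiv), CH2Cl2, 0 °C
Reagents that add atoms: none
Why: Proposed new method: DBU removes the doubly activated C1–H of 7, the β-keto sulfone carbanion adds to the vinylsulfonium salt to give ylide 9, the ylide carbon C5 adds to the C4 ketone to give betaine 10 and the C4 alkoxide displaces diphenyl sulfide from C5; the closest known reaction type is the epoxy-annulation of amino ketones with diphenyl vinyl sulfonium triflate, extended here to a carbocycle and to a carbon acid that keeps no C1–H after the addition (so no cyclopropane can form). The cyclohexane closes by 6-exo-trig attack of the ylide on the carbonyl group and the oxirane by 3-exo-tet displacement. C4 and C5 are controlled by the C3 oxygen and the acetonide: the trans-fused dioxolane holds the forming chair with O2 and O3 equatorial, the C3–O bond antiperiplanar to the forming C4–C5 bond (polar Felkin–Anh) and the C4 methyl equatorial, so the alkoxide is axial and the oxirane ends cis to O3 and trans to O2. Only the betaine with C5–S and C4–O trans-diaxial can close, and because the locked ring cannot flip, diequatorial or cis betaines are expected to return to ylide and ketone, which funnels the material into one C4/C5 configuration. C1 forms as a mixture that does not matter, since the sulfonyl group leaves in step 8 and C1 is then equilibrated. The step needs C- over O-alkylation of the enolate and ring closure faster than loss of the β-oxygen at C2, which the soft sulfonyl-stabilised carbanion, the poor acetal leaving group and 0 °C should secure.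

Step 8
Reactants: 11 epoxy sulfone
Product: 13 (1S,2R,3S,4R,5R)-1-acetyl-4,5-epoxy-2,3-(isopropylidenedioxy)-4-methylcyclohexane (acetyl cis to the oxirane, trans to O2), via C1-epimeric ketone 12 (not isolated)
Conditions: SmI2 (2.5 equiv), MeOH, THF, −78 °C; then DBU (0.2 equiv), CH2Cl2, 0 °C
Reagents that add atoms: none
Why: reductive desulfonylation of the α-sulfonyl ketone by divalent samarium (ketyl formation, loss of sulfinate, protonation of the enolate); both C1 epimers of 11 converge, and enolisation equilibrates C1 to the equatorial acetyl isomer trans to O2 on the ring locked by the trans-fused acetonide (thermodynamic control).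

Step 9
Reactants: 13 methyl ketone
Product: 14 (1S,2R,3S,4R,5R)-4,5-epoxy-2,3-(isopropylidenedioxy)-4-methyl-1-[1-(trifluoromethanesulfonyloxy)ethenyl]cyclohexane
Conditions: KN(SiMe3)2, THF, −78 °C; PhNTf2
Reagents that add atoms: N-phenylbis(trifluoromethanesulfonimide), O=S(=O)(N(c1ccccc1)S(=O)(=O)C(F)(F)F)C(F)(F)F
Why: kinetic deprotonation at the unhindered methyl group (not at the tertiary C1–H) and O-triflation of the enolate give the terminal alkenyl triflate, which fixes C1 because it is no longer enolisable.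

Step 10
Reactants: 15 4-methylpent-3-en-1-ol
Product: 16 4-methylpent-3-enal
Conditions: Dess–Martin periodinane, CH2Cl2, 0 °C; used at once
Reagents that add atoms: none
Why: mild Dess–Martin oxidation gives the β,γ-unsaturated aldehyde, which is used crude before it can move into conjugation.

Step 11
Reactants: 14 alkenyl triflate; 16 4-methylpent-3-enal
Product: 17 (1R,2R,3S,4R,5R,8S)-allylic alcohol: 4,5-epoxy-1-[(3S)-3-hydroxy-6-methylhepta-1,5-dien-2-yl]-2,3-(isopropylidenedioxy)-4-methylcyclohexane
Conditions: CrCl2 (4 equiv), NiCl2 (0.02 equiv), (R)-N-[2-(4-isopropyl-4,5-dihydrooxazol-2-yl)-6-methylphenyl]methanesulfonamide (4.4 equiv), Et3N, THF, 23 °C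
Reagents that add atoms: none
Why: Nozaki–Hiyama–Kishi coupling (zerovalent nickel inserts into the C–OTf bond, the alkenyl group passes to chromium and the trivalent alkenylchromium adds to the aldehyde only); C8 is set by the chiral oxazoline sulfonamide on chromium (reagent control).

Step 12
Reactants: 17 acetonide
Product: 18 (1R,2R,3S,4S,5R,8S)-triol: 4,5-epoxy-1-[(3S)-3-hydroxy-6-methylhepta-1,5-dien-2-yl]-4-methylcyclohexane-2,3-diol
Conditions: AcOH–H2O (4:1), 40 °C
Reagents that add atoms: none
Why: acid hydrolysis of the strained trans-fused acetonide; the oxirane is deactivated by the adjacent C3 oxygen, and a cis epoxy alcohol cannot undergo Payne rearrangement.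

Step 13
Reactants: 18 triol; 19 angelic acid ((Z)-2-methylbut-2-enoic acid)
Product: 21 (1R,2R,3S,4S,5R,8S)-2,8-di-O-angeloyl triol (C3–OH free), via mixed anhydride 20 (not isolated)
Conditions: 19 (2.3 equiv), 2,4,6-trichlorobenzoyl chloride, Et3N, toluene, 23 °C; then 18, 75 °C
Reagents that add atoms: none
Why: Yamaguchi esterification through the mixed anhydride without DMAP, conditions that keep the Z geometry; the allylic C8–OH and the C2–OH should react, while the C3–OH, flanked by the fully substituted C4 and hydrogen-bonded to the cis oxirane oxygen, should stay free.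

Step 14
Reactants: 21 diester alcohol
Product: 22 (1R,2R,4R,5R,8S)-2,8-di-O-angeloyl-4,5-epoxy 3-ketone
Conditions: Dess–Martin periodinane, CH2Cl2, 23 °C
Reagents that add atoms: none
Why: Dess–Martin oxidation of the hindered secondary alcohol; C2 becomes enolisable but already holds the more stable equatorial ester trans to the C1 substituent.

Step 15
Reactants: 22 dienyl ketone
Product: 23 CNP0247177.1, (1R,2R,4R,5R,8S,10R)
Conditions: 1,2:4,5-di-O-isopropylidene-D-erythro-2,3-hexodiulo-2,6-pyranose (0.3 equiv), KHSO5 (as Oxone, 2KHSO5·KHSO4·K2SO4), K2CO3, nBu4NHSO4, MeCN–dimethoxymethane–aqueous Na2B4O7, 0 °C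
Reagents that add atoms: potassium peroxymonosulfate, [K+].[O-]S(=O)(=O)OO
Why: Shi epoxidation by the chiral dioxirane through a spiro transition state; the electron-rich trisubstituted C10=C11 alkene should react ahead of the 1,1-disubstituted C7 alkene and the two conjugated ester alkenes, and the D-fructose-derived ketone should give the 10R oxirane.

**Compound list**
1 | (4R,5R)-2,2-dimethyl-1,3-dioxolane-4,5-dimethanol (2,3-O-isopropylidene-D-threitol) | OC[C@H]1OC(C)(C)O[C@@H]1CO | starting material
2 | [(4R,5R)-5-(hydroxymethyl)-2,2-dimethyl-1,3-dioxolan-4-yl]methyl 4-methylbenzenesulfonate | Cc1ccc(cc1)S(=O)(=O)OC[C@H]1OC(C)(C)O[C@@H]1CO | intermediate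
3 | [(4R,5S)-2,2-dimethyl-5-(phenylsulfonylmethyl)-1,3-dioxolan-4-yl]methanol | O=S(=O)(C[C@H]1OC(C)(C)O[C@@H]1CO)c1ccccc1 | intermediate
4 | (4S,5S)-2,2-dimethyl-5-(phenylsulfonylmethyl)-1,3-dioxolane-4-carbaldehyde | O=S(=O)(C[C@H]1OC(C)(C)O[C@@H]1C=O)c1ccccc1 | intermediate
5 | 1-[(4R,5S)-2,2-dimethyl-5-(phenylsulfonylmethyl)-1,3-dioxolan-4-yl]ethan-1-ol, both carbinol epimers | O=S(=O)(C[C@H]1OC(C)(C)O[C@@H]1C(C)O)c1ccccc1 | intermediate
6 | 1-[(4S,5R)-5-(1-hydroxyethyl)-2,2-dimethyl-1,3-dioxolan-4-yl]-1-(phenylsulfonyl)propan-2-ol, mixture at the three centres outside the ring | CC(O)C([C@H]1OC(C)(C)O[C@@H]1C(C)O)S(=O)(=O)c1ccccc1 | intermediate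
7 | 1-[(4S,5S)-5-acetyl-2,2-dimethyl-1,3-dioxolan-4-yl]-1-(phenylsulfonyl)propan-2-one, both C1 epimers | CC(=O)C([C@H]1OC(C)(C)O[C@@H]1C(C)=O)S(=O)(=O)c1ccccc1 | intermediate
8 | diphenyl(vinyl)sulfonium trifluoromethanesulfonate | C=C[S+](c1ccccc1)c1ccccc1.[O-]S(=O)(=O)C(F)(F)F | starting material
9 | sulfonium ylide: 7 alkylated at C1 by a 2-(diphenylsulfonio)ethan-2-ide arm | CC(=O)C(C[CH-][S+](c1ccccc1)c1ccccc1)([C@H]1OC(C)(C)O[C@@H]1C(C)=O)S(=O)(=O)c1ccccc1 | intermediate (not isolated)
10 | betaine: cyclohexane with axial C4 alkoxide and axial C5 diphenylsulfonio group, trans-fused acetonide | CC(=O)C1(S(=O)(=O)c2ccccc2)C[C@H]([S+](c2ccccc2)c2ccccc2)[C@]([O-])(C)[C@H]2OC(C)(C)O[C@H]12 | intermediate (not isolated)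
11 | 1-acetyl-4,5-epoxy-2,3-(isopropylidenedioxy)-4-methyl-1-(phenylsulfonyl)cyclohexane, (2S,3S,4R,5R), both C1 epimers; oxirane cis to O3, trans to O2 | CC(=O)C1(S(=O)(=O)c2ccccc2)C[C@H]2O[C@@]2(C)[C@H]2OC(C)(C)O[C@H]12 | intermediate
12 | (1R,2R,3S,4R,5R)-1-acetyl-4,5-epoxy-2,3-(isopropylidenedioxy)-4-methylcyclohexane (axial acetyl, C1 epimer of 13) | CC(=O)[C@@H]1C[C@H]2O[C@@]2(C)[C@H]2OC(C)(C)O[C@H]12 | intermediate (not isolated)
13 | (1S,2R,3S,4R,5R)-1-acetyl-4,5-epoxy-2,3-(isopropylidenedioxy)-4-methylcyclohexane | CC(=O)[C@H]1C[C@H]2O[C@@]2(C)[C@H]2OC(C)(C)O[C@H]12 | intermediate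
14 | (1S,2R,3S,4R,5R)-4,5-epoxy-2,3-(isopropylidenedioxy)-4-methyl-1-[1-(trifluoromethanesulfonyloxy)ethenyl]cyclohexane | C=C(OS(=O)(=O)C(F)(F)F)[C@H]1C[C@H]2O[C@@]2(C)[C@H]2OC(C)(C)O[C@H]12 | intermediate
15 | 4-methylpent-3-en-1-ol | CC(C)=CCCO | starting material
16 | 4-methylpent-3-enal | CC(C)=CCC=O | intermediate
17 | (1R,2R,3S,4R,5R,8S)-4,5-epoxy-1-[(3S)-3-hydroxy-6-methylhepta-1,5-dien-2-yl]-2,3-(isopropylidenedioxy)-4-methylcyclohexane | C=C([C@H](CC=C(C)C)O)[C@H]1C[C@H]2O[C@@]2(C)[C@H]2OC(C)(C)O[C@H]12 | intermediate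
18 | (1R,2R,3S,4S,5R,8S)-4,5-epoxy-1-[(3S)-3-hydroxy-6-methylhepta-1,5-dien-2-yl]-4-methylcyclohexane-2,3-diol | C=C([C@H](CC=C(C)C)O)[C@H]1C[C@H]2O[C@@]2(C)[C@@H](O)[C@@H]1O | intermediate
19 | angelic acid, (Z)-2-methylbut-2-enoic acid | C/C=C(/C)C(=O)O | starting material
20 | (Z)-2-methylbut-2-enoic 2,4,6-trichlorobenzoic anhydride | C/C=C(/C)C(=O)OC(=O)c1c(Cl)cc(Cl)cc1Cl | intermediate (not isolated)
21 | (1R,2R,3S,4S,5R,8S)-2,8-di-O-angeloyl derivative of 18, C3–OH free | C=C([C@H](CC=C(C)C)OC(=O)/C(C)=C\C)[C@H]1C[C@H]2O[C@@]2(C)[C@@H](O)[C@@H]1OC(=O)/C(C)=C\C | intermediate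
22 | (1R,2R,4R,5R,8S)-2,8-di-O-angeloyl-4,5-epoxy 3-ketone with the C10=C11 alkene | C=C([C@H](CC=C(C)C)OC(=O)/C(C)=C\C)[C@H]1C[C@H]2O[C@@]2(C)C(=O)[C@@H]1OC(=O)/C(C)=C\C | intermediate
23 | CNP0247177.1: (1R,3R,4R,6R)-4-[(3S)-4-[(2R)-3,3-dimethyloxiran-2-yl]-3-[(Z)-2-methylbut-2-enoyloxy]but-1-en-2-yl]-1-methyl-2-oxo-7-oxabicyclo[4.1.0]heptan-3-yl (Z)-2-methylbut-2-enoate | C=C([C@H](C[C@H]1OC1(C)C)OC(=O)/C(C)=C\C)[C@H]1C[C@H]2O[C@@]2(C)C(=O)[C@@H]1OC(=O)/C(C)=C\C | target

**Count**
Total steps: 15. Longest linear sequence: 14 (steps 1–9 and 11–15; step 10 makes the aldehyde partner).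

**Steps most likely to fail**

1. Step 7. The ring closure may show poor facial selectivity: a betaine with equatorial sulfonium and equatorial oxide could close through a twist-boat to the other C4/C5 configuration. The carbanion may also be lost through elimination of the C2 acetal oxygen before it is alkylated. The fallback uses known chemistry, sets out from 7 and returns at 13. Vinyltriphenylphosphonium bromide and K2CO3 in MeCN at reflux should give, by conjugate addition of the C1 carbanion and intramolecular Wittig olefination of the C4 ketone, the cyclohexene sulfone F1 (C1–C6 bond and C4=C5 alkene made in one operation, no stereocentre at stake). SmI2/MeOH and then DBU, as in step 8, should give the equatorial acetyl cyclohexene F2. Aqueous AcOH should free the allylic diol F3. VO(acac)2 with tBuOOH should deliver oxygen cis to the allylic C3 hydroxyl to give the epoxy diol F4. 2,2-Dimethoxypropane with pyridinium 4-toluenesulfonate should then close the acetonide again, which is 13.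

2. Step 13. Acylation may not stop at two esters (the C3 hydroxyl may also react), or the Z ester may isomerise to the E ester on heating with base. The fallback sets out from 17 and returns at 22, differentiating the hydroxyls one at a time at low temperature. The single hydroxyl of 17 is esterified with 19 under the conditions of step 13 to give the C8 angelate acetonide F5. Aqueous AcOH gives the diol F6. Et3SiCl and imidazole in DMF at −40 °C should silylate only the less hindered O2 to give the silyl ether F7. Dess–Martin oxidation of the remaining C3 hydroxyl gives the ketone F8, and HF·pyridine frees the ketol F9. A second esterification with 19 gives 22.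

3. Step 11. Induction at C8 may be low, and aldehyde 16 may move into conjugation under the amine base before it couples. The fallback sets out from 14 and 16 and returns at 17. Coupling with CrCl2 and catalytic NiCl2 in DMF without ligand gives 17 together with its C8 epimer F10. Dess–Martin oxidation of the mixture gives the cross-conjugated enone F11. Corey–Bakshi–Shibata reduction with the (R)-methyl oxazaborolidine and BH3·SMe2, the alkenyl group acting as the large substituent, should give the 8S alcohol 17.

**Further compounds**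
F1 | step 7 | 1-acetyl-2,3-(isopropylidenedioxy)-4-methyl-1-(phenylsulfonyl)cyclohex-4-ene, trans-fused acetonide, both C1 epimers | CC(=O)C1(S(=O)(=O)c2ccccc2)CC=C(C)[C@H]2OC(C)(C)O[C@H]12
F2 | step 7 | 1-acetyl-2,3-(isopropylidenedioxy)-4-methylcyclohex-4-ene, acetyl trans to O2 | CC(=O)[C@H]1CC=C(C)[C@H]2OC(C)(C)O[C@H]12
F3 | step 7 | 1-acetyl-4-methylcyclohex-4-ene-2,3-diol, trans diol, acetyl trans to O2 | CC(=O)[C@H]1CC=C(C)[C@@H](O)[C@@H]1O
F4 | step 7 | 1-acetyl-4,5-epoxy-4-methylcyclohexane-2,3-diol, oxirane cis to the C3 hydroxyl | CC(=O)[C@H]1C[C@H]2O[C@@]2(C)[C@@H](O)[C@@H]1O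
F5 | step 13 | 8-O-angeloyl derivative of 17 | C=C([C@H](CC=C(C)C)OC(=O)/C(C)=C\C)[C@H]1C[C@H]2O[C@@]2(C)[C@H]2OC(C)(C)O[C@H]12
F6 | step 13 | 8-O-angeloyl 2,3-diol | C=C([C@H](CC=C(C)C)OC(=O)/C(C)=C\C)[C@H]1C[C@H]2O[C@@]2(C)[C@@H](O)[C@@H]1O
F7 | step 13 | 8-O-angeloyl 2-O-triethylsilyl 3-ol | C=C([C@H](CC=C(C)C)OC(=O)/C(C)=C\C)[C@H]1C[C@H]2O[C@@]2(C)[C@@H](O)[C@@H]1O[Si](CC)(CC)CC
F8 | step 13 | 8-O-angeloyl 2-O-triethylsilyl 3-ketone | C=C([C@H](CC=C(C)C)OC(=O)/C(C)=C\C)[C@H]1C[C@H]2O[C@@]2(C)C(=O)[C@@H]1O[Si](CC)(CC)CC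
F9 | step 13 | 8-O-angeloyl 2-hydroxy 3-ketone | C=C([C@H](CC=C(C)C)OC(=O)/C(C)=C\C)[C@H]1C[C@H]2O[C@@]2(C)C(=O)[C@@H]1O
F10 | step 11 | C8 epimer of 17 (8R) | C=C([C@@H](CC=C(C)C)O)[C@H]1C[C@H]2O[C@@]2(C)[C@H]2OC(C)(C)O[C@H]12
F11 | step 11 | C8 ketone (enone) derived from 17 | C=C(C(=O)CC=C(C)C)[C@H]1C[C@H]2O[C@@]2(C)[C@H]2OC(C)(C)O[C@H]12
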